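**Retrosynthetic overview**

- The target is cut at the CH2–ring carbon bond into an enantiopure dearomatised acylphloroglucinol (trione) and a cyclopentane hydroxy-aldehyde. They are joined by Knoevenagel condensation and hydride transfer, and the aldehyde is released in the flask from a 1,3-diol.
- The diol comes from a cis-fused bicyclic β-lactone. Its cyclopentane and oxetanone rings form together in one aldol-lactonisation of an acyclic keto acid, which sets the two new cyclopentane stereocentres from the isopropenyl-bearing one.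
- The keto acid comes from (+)-limonene oxide by oxidative cleavage; the limonene ring is sacrificed and its stereocentre kept.
- The trione comes from 2-methylphloroglucinol by acylation, chlorine blocking of the free ring carbon, and catalytic asymmetric dearomative prenylation that sets the quaternary centre.
- Ring order: cyclopentane and β-lactone together (key step), then the β-lactone is opened; the six-membered carbocycle is carried through from the arene.

The enantiomer of the ligand that gives the (6R) quaternary centre is used in step 7.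

**Route**

Step 1
Reactants: 1 (+)-limonene oxide, (4R)-1-methyl-4-(prop-1-en-2-yl)-7-oxabicyclo[4.1.0]heptane (commercial cis/trans mixture)
Product: 2 (3R)-6-oxo-3-(prop-1-en-2-yl)heptanal
Conditions: H5IO6 (1.2 equiv), THF/H2O, 0 °C → rt
Reagents that add atoms: water, O
Why: Periodic acid hydrolyses the epoxide and cleaves the resulting glycol (Malaprade-type cleavage), so both epoxide isomers converge on one keto-aldehyde and the isopropenyl-bearing stereocentre is untouched.

Step 2
Reactants: 2 (3R)-6-oxo-3-(prop-1-en-2-yl)heptanal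
Product: 3 (3R)-6-oxo-3-(prop-1-en-2-yl)heptanoic acid
Conditions: NaClO2, NaH2PO4, 2-methyl-2-butene, tBuOH/H2O, 0 °C → rt
Reagents that add atoms: sodium chlorite, [Na+].[O-]Cl=O
Why: Pinnick oxidation converts the aldehyde to the acid without touching the ketone or the alkene, because the scavenger removes the hypochlorite.

Step 3
Reactants: 3 (3R)-6-oxo-3-(prop-1-en-2-yl)heptanoic acid
Product: 6 (1S,2R,5R)-5-methyl-2-(prop-1-en-2-yl)-6-oxabicyclo[3.2.0]heptan-7-one, via tosyl mixed anhydride 4 (not isolated), via acylpyridinium tosylate 5 (not isolated)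
Conditions: TsCl (1.3 equiv), 4-(pyrrolidin-1-yl)pyridine (1.0 equiv), iPr2NEt (1 equiv, proton shuttle), K2CO3 (3 equiv), CH2Cl2, rt
Reagents that add atoms: none
Why: In this nucleophile-catalysed aldol-lactonisation the ammonium enolate adds to the methyl ketone from the conformer that keeps the allylic C–H, not the isopropenyl group, in the enolate plane (A1,3 strain), so the new C–C bond forms anti to isopropenyl, and the four-membered ring can only close cis, which fixes the carbonyl carbon and the tertiary oxygen on the same face; cyclopentane and β-lactone form in this one operation, with close precedent for high diastereoselectivity on 3-substituted 6-oxo acids.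

Step 4
Reactants: 6 (1S,2R,5R)-5-methyl-2-(prop-1-en-2-yl)-6-oxabicyclo[3.2.0]heptan-7-one
Product: 7 (1R,2R,3R)-2-(hydroxymethyl)-1-methyl-3-(prop-1-en-2-yl)cyclopentan-1-ol
Conditions: LiAlH4, THF, 0 °C; aqueous work-up
Reagents that add atoms: none
Why: Hydride reduction of the strained lactone by acyl–oxygen cleavage gives the 1,3-diol with the tertiary C–O bond and all three stereocentres intact.

Step 5
Reactants: 8 2-methylbenzene-1,3,5-triol (2-methylphloroglucinol)
Product: 9 1-(2,4,6-trihydroxy-3-methylphenyl)-2-methylpropan-1-one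
Conditions: isobutyryl chloride (1.05 equiv), AlCl3 (3.5 equiv), PhNO2/CH2Cl2, 0 → 40 °C; aq. HCl work-up
Reagents that add atoms: isobutyryl chloride, CC(C)C(Cl)=O
Why: Friedel–Crafts acylation of the symmetric triol occurs once at one of the two equivalent free positions, and the chelated ketone deactivates the ring against a second acylation.

Step 6
Reactants: 9 1-(2,4,6-trihydroxy-3-methylphenyl)-2-methylpropan-1-one
Product: 10 1-(3-chloro-2,4,6-trihydroxy-5-methylphenyl)-2-methylpropan-1-one
Conditions: N-chlorosuccinimide (1.0 equiv), THF, −20 → 0 °C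
Reagents that add atoms: N-chlorosuccinimide, O=C1CCC(=O)N1Cl
Why: Electrophilic aromatic chlorination takes the only free ring carbon, which blocks it so that the next C-alkylation can occur only at the methyl-bearing carbon.

Step 7
Reactants: 10 1-(3-chloro-2,4,6-trihydroxy-5-methylphenyl)-2-methylpropan-1-one
Product: 12 (6R)-3,5-dihydroxy-6-methyl-6-(3-methylbut-2-en-1-yl)-2-(2-methylpropanoyl)cyclohexa-2,4-dien-1-one, via chloro trione 11 (not isolated)
Conditions: prenyl methyl carbonate (1.2 equiv), Pd2(dba)3·CHCl3 (2.5 mol %; dba = dibenzylideneacetone, zerovalent palladium), trans-N,N'-bis[2-(diphenylphosphanyl)benzoyl]cyclohexane-1,2-diamine (7.5 mol %; enantiomer chosen for the 6R configuration of 12), CH2Cl2, 0 °C → rt; then AcOH, Zn dust, rt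
Reagents that add atoms: 3-methylbut-2-en-1-yl methyl carbonate, COC(=O)OCC=C(C)C
Why: Proposed new method: zerovalent palladium ionises the carbonate to a π-prenyl cation and methoxide, the phloroglucinolate (free carbon blocked by chlorine, O-prenyl ethers re-ionise) attacks the unhindered CH2 terminus through its methyl-bearing carbon inside the chiral pocket of the diamide bisphosphine, which distinguishes the acyl flank from the chlorine flank of the flat anion and so selects one enantiotopic face to set the quaternary centre, and Zn/AcOH then reduces the C–Cl bond of the α-chloro-β-diketone; the closest known reaction types are the Tsuji–Trost asymmetric allylic alkylation used to dearomatise substituted naphthols and the racemic palladium-catalysed alkylative dearomatisation of acylphloroglucinols.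

Step 8
Reactants: 7 (1R,2R,3R)-2-(hydroxymethyl)-1-methyl-3-(prop-1-en-2-yl)cyclopentan-1-ol; 12 (6R)-3,5-dihydroxy-6-methyl-6-(3-methylbut-2-en-1-yl)-2-(2-methylpropanoyl)cyclohexa-2,4-dien-1-one
Product: 15 (6R)-3,5-dihydroxy-4-{[(1S,2R,5R)-2-hydroxy-2-methyl-5-(prop-1-en-2-yl)cyclopentyl]methyl}-6-methyl-6-(3-methylbut-2-en-1-yl)-2-(2-methylpropanoyl)cyclohexa-2,4-dien-1-one (target), via hydroxy aldehyde 13 (not isolated), via alkylidene trione 14 (not isolated)
Conditions: 7, PhI(OAc)2 (1.1 equiv), 2,2,6,6-tetramethylpiperidin-1-oxyl (TEMPO, 10 mol %), CH2Cl2, 0 °C → rt; then 12 (1.0 equiv), L-proline (20 mol %), diethyl 2,6-dimethyl-1,4-dihydropyridine-3,5-dicarboxylate (Hantzsch ester, 1.3 equiv), rt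
Reagents that add atoms: none
Why: TEMPO/PhI(OAc)2 oxidises the only oxidisable (primary) hydroxyl, the acidic trione then condenses with the aldehyde (Knoevenagel condensation) and the alkylidene trione is reduced at its exocyclic carbon by hydride transfer from the Hantzsch ester (organocatalytic three-component reductive alkylation), which creates no new stereocentre and leaves the carbon next to the former aldehyde in its stable configuration, trans to isopropenyl and cis to the hydroxyl.

**Compound list**

1 | (+)-limonene oxide, (4R)-1-methyl-4-(prop-1-en-2-yl)-7-oxabicyclo[4.1.0]heptane, cis/trans mixture at the epoxide | CC12OC1C[C@@H](CC2)C(C)=C | starting material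
2 | (3R)-6-oxo-3-(prop-1-en-2-yl)heptanal | O=CC[C@@H](CCC(C)=O)C(=C)C | intermediate
3 | (3R)-6-oxo-3-(prop-1-en-2-yl)heptanoic acid | OC(=O)C[C@@H](CCC(C)=O)C(=C)C | intermediate
4 | (3R)-6-oxo-3-(prop-1-en-2-yl)heptanoic 4-methylbenzenesulfonic anhydride | Cc1ccc(cc1)S(=O)(=O)OC(=O)C[C@@H](CCC(C)=O)C(=C)C | intermediate (not isolated)
5 | 1-[(3R)-6-oxo-3-(prop-1-en-2-yl)heptanoyl]-4-(pyrrolidin-1-yl)pyridin-1-ium 4-methylbenzenesulfonate | O=C(C[C@@H](CCC(C)=O)C(=C)C)[n+]1ccc(cc1)N1CCCC1.Cc1ccc(cc1)S(=O)(=O)[O-] | intermediate (not isolated)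
6 | (1S,2R,5R)-5-methyl-2-(prop-1-en-2-yl)-6-oxabicyclo[3.2.0]heptan-7-one (cis-fused β-lactone, isopropenyl anti to the lactone) | C=C(C)[C@@H]1CC[C@@]2(C)OC(=O)[C@@H]12 | intermediate
7 | (1R,2R,3R)-2-(hydroxymethyl)-1-methyl-3-(prop-1-en-2-yl)cyclopentan-1-ol | C=C(C)[C@@H]1CC[C@@](C)(O)[C@H]1CO | intermediate
8 | 2-methylbenzene-1,3,5-triol | Cc1c(O)cc(O)cc1O | starting material
9 | 1-(2,4,6-trihydroxy-3-methylphenyl)-2-methylpropan-1-one | CC(C)C(=O)c1c(O)cc(O)c(C)c1O | intermediate
10 | 1-(3-chloro-2,4,6-trihydroxy-5-methylphenyl)-2-methylpropan-1-one | CC(C)C(=O)c1c(O)c(Cl)c(O)c(C)c1O | intermediate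
11 | (6R)-4-chloro-3,5-dihydroxy-6-methyl-6-(3-methylbut-2-en-1-yl)-2-(2-methylpropanoyl)cyclohexa-2,4-dien-1-one | CC(C)C(=O)C1=C(O)C(Cl)=C(O)[C@@](C)(CC=C(C)C)C1=O | intermediate (not isolated)
12 | (6R)-3,5-dihydroxy-6-methyl-6-(3-methylbut-2-en-1-yl)-2-(2-methylpropanoyl)cyclohexa-2,4-dien-1-one | CC(C)C(=O)C1=C(O)C=C(O)[C@@](C)(CC=C(C)C)C1=O | intermediate
13 | (1S,2R,5R)-2-hydroxy-2-methyl-5-(prop-1-en-2-yl)cyclopentane-1-carbaldehyde | C=C(C)[C@@H]1CC[C@@](C)(O)[C@H]1C=O | intermediate (not isolated)
14 | Knoevenagel adduct of 12 and 13: trione 12 carrying at its free ring carbon an exocyclic C=CH bond to the former aldehyde carbon of 13, all stereocentres as in 12 and 13 | C=C(C)[C@@H]1CC[C@@](C)(O)[C@H]1C=C2C(=O)[C@@](C)(CC=C(C)C)C(=O)C(C(=O)C(C)C)=C2O | intermediate (not isolated)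
15 | (6R)-3,5-dihydroxy-4-{[(1S,2R,5R)-2-hydroxy-2-methyl-5-(prop-1-en-2-yl)cyclopentyl]methyl}-6-methyl-6-(3-methylbut-2-en-1-yl)-2-(2-methylpropanoyl)cyclohexa-2,4-dien-1-one | C=C(C)[C@@H]1CC[C@@](C)(O)[C@H]1CC1=C(O)[C@@](C)(CC=C(C)C)C(=O)C(C(=O)C(C)C)=C1O | target

**Totals and risks**

Total step count: 8. Longest linear sequence: 5 steps (1 → 2 → 3 → 6 → 7 → 15); the trione branch is 3 steps (8 → 9 → 10 → 12).

Steps most likely to fail:

Step 7 (site- and enantioselective dearomative prenylation; the asymmetric version is untested on this anion and O-alkylation or low ee are possible). The fallback sets out from 10: C-prenylation without a chiral catalyst (prenyl bromide, aqueous KOH, 0 °C) gives the racemic chloro trione F3, which Zn/AcOH dechlorinates to the racemic trione F4. F4 is taken through step 8 with diol 7 and gives 15 together with its (6S)-epimer F5. The two diastereomers are separated by preparative HPLC, and the route is rejoined at 15.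

Step 8 (the free β-hydroxy aldehyde 13 can dehydrate or undergo retro-aldol cleavage before it condenses, and the alkylidene 14 can add a second trione). The fallback sets out from 6: ring-opening with MeNH(OMe)·HCl and Me2AlCl gives the Weinreb amide F6, and Et3SiOTf/2,6-lutidine gives its triethylsilyl ether F7. Reduction with iBu2AlH at −78 °C gives the silyl-protected aldehyde F8, which cannot undergo retro-aldol cleavage and can be purified. Condensation with 12 under L-proline/Hantzsch ester conditions gives the silyl ether F9, and HF·pyridine releases the tertiary alcohol, rejoining the route at 15.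

Step 3 (the key bicyclisation; oligomeric acylation, loss of CO2 from the β-lactone or a lower diastereomer ratio would all hurt). The fallback sets out from 3: thioesterification (PhSH, N,N'-dicyclohexylcarbodiimide, 4-(dimethylamino)pyridine) gives the S-phenyl thioester F1. Soft enolisation with TiCl4/iPr2NEt at −78 °C effects an intramolecular aldol addition to the methyl ketone, where the titanium chelate between thioester and alkoxide enforces the cis hydroxy thioester F2 and the same allylic-strain control keeps isopropenyl trans. LiAlH4 reduces F2 to diol 7, where the route is rejoined.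

**Further compounds**

F1 | step 3 | S-phenyl (3R)-6-oxo-3-(prop-1-en-2-yl)heptanethioate | O=C(C[C@@H](CCC(C)=O)C(=C)C)Sc1ccccc1
F2 | step 3 | S-phenyl (1S,2R,5R)-2-hydroxy-2-methyl-5-(prop-1-en-2-yl)cyclopentane-1-carbothioate | C=C(C)[C@@H]1CC[C@@](C)(O)[C@H]1C(=O)Sc1ccccc1
F3 | step 7 | racemic 4-chloro-3,5-dihydroxy-6-methyl-6-(3-methylbut-2-en-1-yl)-2-(2-methylpropanoyl)cyclohexa-2,4-dien-1-one | CC(C)C(=O)C1=C(O)C(Cl)=C(O)C(C)(CC=C(C)C)C1=O
F4 | step 7 | racemic 3,5-dihydroxy-6-methyl-6-(3-methylbut-2-en-1-yl)-2-(2-methylpropanoyl)cyclohexa-2,4-dien-1-one | CC(C)C(=O)C1=C(O)C=C(O)C(C)(CC=C(C)C)C1=O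
F5 | step 7 | (6S)-3,5-dihydroxy-4-{[(1S,2R,5R)-2-hydroxy-2-methyl-5-(prop-1-en-2-yl)cyclopentyl]methyl}-6-methyl-6-(3-methylbut-2-en-1-yl)-2-(2-methylpropanoyl)cyclohexa-2,4-dien-1-one | C=C(C)[C@@H]1CC[C@@](C)(O)[C@H]1CC1=C(O)[C@](C)(CC=C(C)C)C(=O)C(C(=O)C(C)C)=C1O
F6 | step 8 | (1S,2R,5R)-2-hydroxy-N-methoxy-N,2-dimethyl-5-(prop-1-en-2-yl)cyclopentane-1-carboxamide | C=C(C)[C@@H]1CC[C@@](C)(O)[C@H]1C(=O)N(C)OC
F7 | step 8 | (1S,2R,5R)-N-methoxy-N,2-dimethyl-5-(prop-1-en-2-yl)-2-[(triethylsilyl)oxy]cyclopentane-1-carboxamide | C=C(C)[C@@H]1CC[C@@](C)(O[Si](CC)(CC)CC)[C@H]1C(=O)N(C)OC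
F8 | step 8 | (1S,2R,5R)-2-methyl-5-(prop-1-en-2-yl)-2-[(triethylsilyl)oxy]cyclopentane-1-carbaldehyde | C=C(C)[C@@H]1CC[C@@](C)(O[Si](CC)(CC)CC)[C@H]1C=O
F9 | step 8 | triethylsilyl ether of 15 at the tertiary cyclopentyl hydroxyl | C=C(C)[C@@H]1CC[C@@](C)(O[Si](CC)(CC)CC)[C@H]1CC1=C(O)[C@@](C)(CC=C(C)C)C(=O)C(C(=O)C(C)C)=C1O
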